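- We start from the leftover: let a be the fraction of the charged starting material still free, reckoned as one minus homo dimer minus target, the two products we can read.

the same everywhere: added ligand 0.11 mM

|  | starting material | second substrate | capture agent | free catalyst | temperature | remark | time |
|---|---|---|---|---|---|---|---|
| dawn | 10 mM | 1 equiv | 3 mM | 2 mol% | 110 °C | run made earlier |  |
| autumn | 10 mM | 1 equiv | 3 mM | 3 mol% | 110 °C | run made earlier |  |
| ash | 10 mM | 1.00 equiv | 3.00 mM | 2 mol% | 110 °C | everything together at the start | 15 h |
| larch | 10 mM | 1.00 equiv (fed, over 6.0 h) | 3.00 mM | 2 mol% | 110 °C | all else is in the flask from the start; the feed brings no volume worth counting | 15 h |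
| cedar | 10 mM | 1.00 equiv (in portions, 5, over 6.0 h) | 3.00 mM | 2 mol% | 110 °C | first portion at the start, last at 6.0 h | 15 h |
| alder | 10 mM (fed, over 6.0 h) | 1.00 equiv | 3.00 mM | 2 mol% |  | the addition at 80 °C, then warmed to 110 °C; the feed brings no volume worth counting | 15 h |

| run | time / h | homo dimer / % | target / % |
|---|---|---|---|
| dawn | 0.833 | 13.3 | 5.5 |
| dawn | 2.50 | 27.8 | 13.5 |
| dawn | 4.00 | 36.5 | 16.6 |
| dawn | 6.00 | 41.6 | 18.6 |
| dawn | 10.0 | 51.1 | 21.7 |
| autumn | 0.667 | 10.2 | 7.9 |
| autumn | 1.33 | 16.8 | 13.0 |
| autumn | 2.00 | 21.9 | 16.9 |
| autumn | 2.50 | 24.7 | 19.5 |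
| autumn | 3.00 | 28.2 | 22.2 |

(readings scatter by 0.5 percentage points)

- percentages count the starting material that a species holds: one homo dimer counts as two
- the numbers in the tables scatter with a standard deviation of 0.5 percentage points
- the earlier runs do not show what temperature does; that part of a forecast is a guess

1. the flask with the highest amount of homo dimer, in percent of the starting material charged ("all alike" if they lie within 1.5 percentage points) (ash / larch / cedar / alder / all alike)
2. final homo dimer, as a percentage of the starting material charged, in ash
3. final homo dimer, as a percentage of the starting material charged, in larch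
4. final homo dimer, as a percentage of the starting material charged, in cedar
5. final homo dimer, as a percentage of the starting material charged, in alder

- If two starting material meet to make homo dimer, a falls at a pace proportional to a squared. The inverse of a then climbs in a straight line, at a slope κ, the clock rate of the dimer. This is a second-order decay, not an exponential: its time constant stretches as a falls.
- We read κ from the autumn run, at 3 mol% free catalyst, taking the homo dimer gained between first and last reading and dividing by the time and by the product of the two leftovers: 0.190 h⁻¹. The dawn run, at 2 mol%, reads 0.187 h⁻¹, so we treat the clock as free of the catalyst.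
- Ash has dawn's charges, and dawn's last reading leaves a at 27.2%. Running the clock on to 15 h gives our own a of 21.6%.
- Dawn's target gained 3.1 percentage points over its last 4.00 h. Guessing half that pace for the tail gives 23.6% target, so we commit to 54.7% homo dimer in ash.
- The weak link is the target. Per unit of a, dawn's target pace fell from 0.0686 h⁻¹ early to 0.0231 h⁻¹ late, which we take as a sign that the catalyst fades, and both runs held the second substrate at one charge. They cannot tell us whether feeding it slowly raises or lowers the target. At a fixed leftover each point of target is a point less of homo dimer, so for larch we keep 54.7% with the direction open.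
- The forecast named larch as highest, with 56% in ash, 64% in larch, 63% in cedar and 50% in alder, reasoning “Starving that substrate then slows the target while the dimer keeps running”. For larch the forecast stands above our 54.7%.
- The flasks ended at 55.5% homo dimer in ash, 48.4% in larch, 49.1% in cedar and 50.7% in alder, so ash stands highest. What ran was this:

    free catalyst + added ligand ⇌ idle complex (K = 8200 M⁻¹, k = 1400 M⁻¹ h⁻¹, Ea = 80.0 kJ mol⁻¹, ΔH = −38.0 kJ mol⁻¹)
    catalyst intermediate A → free catalyst + target (k = 360 h⁻¹, Ea = 101 kJ mol⁻¹)
    catalyst intermediate B → free catalyst + second product (k = 14.0 h⁻¹, Ea = 99.0 kJ mol⁻¹)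
    starting material + free catalyst ⇌ catalyst intermediate A (K = 670 M⁻¹, k = 630 M⁻¹ h⁻¹, Ea = 61.0 kJ mol⁻¹, ΔH = 39.0 kJ mol⁻¹)
    catalyst intermediate B + capture agent → trapped intermediate (k = 280 M⁻¹ h⁻¹, Ea = 51.0 kJ mol⁻¹)
    second substrate + free catalyst ⇌ catalyst intermediate B (K = 54.0 M⁻¹, k = 1400 M⁻¹ h⁻¹, Ea = 75.0 kJ mol⁻¹, ΔH = 12.0 kJ mol⁻¹)
    2 starting material → homo dimer (k = 9.20 M⁻¹ h⁻¹, Ea = 60.0 kJ mol⁻¹)
    (constants at 110 °C)

- Larch ended with 33.0% target against 23.3% in ash, on leftovers of 18.6% and 21.2%, and its trapped intermediate stood at 74.0% of the catalyst against 81.2% in ash. The clock running with no target at all leaves 26.0% after 15 h. In a further flask like ash but with 7.5 mM capture agent, the target reached 13.2%, and the starting material stood at 24.6% with homo dimer at 62.2%.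

(Readings and results stem from a simulated flask for an exercise; noise was put on by code.)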